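**Plan**
1. Retrosynthesis: the C4–OCH3 bond at the quaternary carbon is cut first (oxidative dearomatisation in reverse), which turns the cross-conjugated dienone ring A into a para-alkylphenol. The C8–C4 bond between ring A and the side chain is cut next, to a 4-bromophenol and a secondary boronic ester. Last come the C2–allyl bond (Claisen) and a C8–B bond (protoboration of isoeugenol).
2. Enabling feature: C4 lies para to the C1 carbonyl, so ring A is a phenol at a higher oxidation level. As the para carbon of a phenoxide, C4 takes the C8 alkyl group from boron when the phenoxide oxygen is oxidised; as the para carbon of the phenol it later takes up methanol.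
3. Forward: the ring A fragment (2 steps) and the side-chain fragment (2 steps) are made from two bought benzene rings and joined at C8–C4 in step 5. Ring A is dearomatised to the dienone in step 6 and the silyl ether is removed in step 7; no ring is built.
4. Stereochemistry: C8 is set by a copper-catalysed enantioselective protoboration (step 4) and carried into the C–C bond with retention (step 5). C4 is set in step 6 under control of C8 (methanol enters anti to the CH2Ar arm); this control is expected to be modest, and the 4-epimer is removed by chromatography.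

Key step: step 5

Remark: commercial isoeugenol is taken as its (E) isomer (E-rich material, enriched before use if needed); the sense of induction in step 4 is fixed by the choice of ligand antipode.

**Step 1**
Reactants: 1 4-bromo-3-methoxyphenol; 2 allyl bromide
Product: 3 1-bromo-2-methoxy-4-(prop-2-en-1-yloxy)benzene
Conditions: K2CO3, acetone, reflux
Reagents that add atoms: allyl bromide (2) | C=CCBr
Why: Williamson ether synthesis, the phenoxide displacing bromide from the allylic carbon (SN2).

**Step 2**
Reactants: 3 1-bromo-2-methoxy-4-(prop-2-en-1-yloxy)benzene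
Product: 4 4-bromo-5-methoxy-2-(prop-2-en-1-yl)phenol
Conditions: PhNEt2, 190 °C
Reagents that add atoms: none
Why: Aromatic Claisen rearrangement ([3,3]-sigmatropic shift, then tautomerisation to the phenol); of the two ortho carbons the one para to the methoxy group should be preferred, because the other is flanked by the methoxy group, whose methyl is pushed toward it by the neighbouring bromine.

**Step 3**
Reactants: 5 (E)-isoeugenol, 2-methoxy-4-[(1E)-prop-1-en-1-yl]phenol
Product: 6 {2-methoxy-4-[(1E)-prop-1-en-1-yl]phenoxy}tri(propan-2-yl)silane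
Conditions: TIPSCl, imidazole, DMF, rt
Reagents that add atoms: chlorotri(propan-2-yl)silane (TIPSCl) | CC(C)[Si](Cl)(C(C)C)C(C)C
Why: Imidazole-promoted silylation of the phenol; the bulky triisopropylsilyl ether should withstand the alkoxide of step 4, the organolithium reagents of step 5 and PhI(OAc)2, and leaves with fluoride at the end.

**Step 4**
Reactants: 6 {2-methoxy-4-[(1E)-prop-1-en-1-yl]phenoxy}tri(propan-2-yl)silane
Product: 7 2-[(2R)-1-{3-methoxy-4-[tri(propan-2-yl)silyloxy]phenyl}propan-2-yl]-4,4,5,5-tetramethyl-1,3,2-dioxaborolane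
Conditions: B2pin2, CuCl (5 mol %), chiral imidazolinium salt (N-heterocyclic carbene precursor, 5 mol %), NaOtBu (cat.), MeOH (2 equiv), THF, −50 °C
Reagents that add atoms: bis(pinacolato)diboron (B2pin2) | CC1(C)OB(OC1(C)C)B1OC(C)(C)C(C)(C)O1
Why: Copper-catalysed enantioselective protoboration of a β-methylstyrene, in which the Cu–Bpin species adds with boron at the carbon remote from the aryl ring and copper at the benzylic carbon, methanol protonates the C–Cu bond, and the chiral carbene ligand sets the C8 stereocentre by face selection, the ligand antipode used being the one that gives the (R) ester.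

**Step 5**
Reactants: 4 4-bromo-5-methoxy-2-(prop-2-en-1-yl)phenol; 7 2-[(2R)-1-{3-methoxy-4-[tri(propan-2-yl)silyloxy]phenyl}propan-2-yl]-4,4,5,5-tetramethyl-1,3,2-dioxaborolane
Product: 11 5-methoxy-4-[(2R)-1-{3-methoxy-4-[tri(propan-2-yl)silyloxy]phenyl}propan-2-yl]-2-(prop-2-en-1-yl)phenol, via dilithiated phenoxide 8 (not isolated), via lithium boronate complex 9 (not isolated), via boryl dienone 10 (not isolated)
Conditions: 4, n-BuLi (1 equiv) then t-BuLi (2 equiv), THF, −78 °C; 7, −78 °C to rt; Ph3BiF2, −78 °C to rt; aq. NH4Cl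
Reagents that add atoms: none
Why: Bromine–lithium exchange on the lithium phenoxide gives the para-lithiated phenoxide 8, which adds to the boron of 7 to give the tetracoordinate boronate 9; Ph3BiF2 then oxidises the phenoxide oxygen, and as triphenylbismuthane leaves, the secondary alkyl group shifts from boron to the ipso carbon C4 (1,2-metallate rearrangement) to give the dearomatised 4-alkyl-4-boryl dienone 10, which rearomatises with loss of the boryl group. The closest known reaction type is the enantiospecific coupling of secondary boronic esters with para-lithiated phenoxides triggered by pentavalent bismuth (Ph3BiF2). No ring is closed. No new stereocentre is made: the shift is suprafacial at the migrating carbon, so C8 passes from 7 to 11 with retention, and both carry the (R) descriptor. The step needs the alkyl group to go to C4 only, which the position of bromine in 4 secures, and it needs the allyl group to stay untouched, which the absence of a transition-metal hydride and of an electrophilic halogen secures. The alkyl group and not a pinacol oxygen migrates, because only the B–C bond can donate into the electron-poor ring.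

**Step 6**
Reactants: 11 5-methoxy-4-[(2R)-1-{3-methoxy-4-[tri(propan-2-yl)silyloxy]phenyl}propan-2-yl]-2-(prop-2-en-1-yl)phenol
Product: 12 (4R)-4,5-dimethoxy-4-[(2R)-1-{3-methoxy-4-[tri(propan-2-yl)silyloxy]phenyl}propan-2-yl]-2-(prop-2-en-1-yl)cyclohexa-2,5-dien-1-one
Conditions: PhI(OAc)2, MeOH, 0 °C
Reagents that add atoms: methanol | CO
Why: Oxidative dearomatisation of a para-alkylphenol with PhI(OAc)2 in methanol (para-quinol ether formation), in which solvent methanol adds to C4 of the oxidised phenol faster than the tethered aryl ring can; the C4 stereocentre is set by substrate control, the C8–H bond lying in the ring plane next to the C5 methoxy group (allylic 1,3-strain) so that methanol enters on the methyl face, away from the CH2Ar arm, which should favour the (4R) isomer, and the (4S) epimer is removed by chromatography.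

**Step 7**
Reactants: 12 (4R)-4,5-dimethoxy-4-[(2R)-1-{3-methoxy-4-[tri(propan-2-yl)silyloxy]phenyl}propan-2-yl]-2-(prop-2-en-1-yl)cyclohexa-2,5-dien-1-one
Product: 13 (4R)-4-[(2R)-1-(4-hydroxy-3-methoxyphenyl)propan-2-yl]-4,5-dimethoxy-2-(prop-2-en-1-yl)cyclohexa-2,5-dien-1-one
Conditions: Bu4NF, AcOH, THF, 0 °C
Reagents that add atoms: none
Why: Fluoride-mediated cleavage of the aryl silyl ether, with acetic acid buffering the phenoxide so that the dienone, which has no epimerisable centre, is left as it is.

**Compound list**
1 | 4-bromo-3-methoxyphenol | COc1cc(O)ccc1Br | starting material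
2 | allyl bromide (3-bromoprop-1-ene) | C=CCBr | starting material
3 | 1-bromo-2-methoxy-4-(prop-2-en-1-yloxy)benzene | C=CCOc1ccc(Br)c(OC)c1 | intermediate
4 | 4-bromo-5-methoxy-2-(prop-2-en-1-yl)phenol | C=CCc1cc(Br)c(OC)cc1O | intermediate
5 | (E)-isoeugenol, 2-methoxy-4-[(1E)-prop-1-en-1-yl]phenol | C/C=C/c1ccc(O)c(OC)c1 | starting material
6 | {2-methoxy-4-[(1E)-prop-1-en-1-yl]phenoxy}tri(propan-2-yl)silane | C/C=C/c1ccc(O[Si](C(C)C)(C(C)C)C(C)C)c(OC)c1 | intermediate
7 | 2-[(2R)-1-{3-methoxy-4-[tri(propan-2-yl)silyloxy]phenyl}propan-2-yl]-4,4,5,5-tetramethyl-1,3,2-dioxaborolane | C[C@H](Cc1ccc(O[Si](C(C)C)(C(C)C)C(C)C)c(OC)c1)B1OC(C)(C)C(C)(C)O1 | intermediate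
8 | lithium 4-lithio-5-methoxy-2-(prop-2-en-1-yl)phenoxide (dilithiated phenoxide, formed in the flask) | [Li]Oc1cc(OC)c([Li])cc1CC=C | intermediate
9 | dilithium salt of the boronate from 8 and 7, boron bound to ring carbon C4, to the (2R) alkyl group and to pinacol (formed in the flask) | [Li+].[Li+].[O-]c1cc(OC)c(cc1CC=C)[B-]1(OC(C)(C)C(C)(C)O1)[C@H](C)Cc1ccc(O[Si](C(C)C)(C(C)C)C(C)C)c(OC)c1 | intermediate
10 | 5-methoxy-4-[(2R)-1-{3-methoxy-4-[tri(propan-2-yl)silyloxy]phenyl}propan-2-yl]-2-(prop-2-en-1-yl)-4-(4,4,5,5-tetramethyl-1,3,2-dioxaborolan-2-yl)cyclohexa-2,5-dien-1-one (boryl dienone, formed in the flask; C4 configuration not defined and without consequence) | C=CCC1=CC(B2OC(C)(C)C(C)(C)O2)([C@H](C)Cc2ccc(O[Si](C(C)C)(C(C)C)C(C)C)c(OC)c2)C(OC)=CC1=O | intermediate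
11 | 5-methoxy-4-[(2R)-1-{3-methoxy-4-[tri(propan-2-yl)silyloxy]phenyl}propan-2-yl]-2-(prop-2-en-1-yl)phenol | C=CCc1cc([C@H](C)Cc2ccc(O[Si](C(C)C)(C(C)C)C(C)C)c(OC)c2)c(OC)cc1O | intermediate
12 | (4R)-4,5-dimethoxy-4-[(2R)-1-{3-methoxy-4-[tri(propan-2-yl)silyloxy]phenyl}propan-2-yl]-2-(prop-2-en-1-yl)cyclohexa-2,5-dien-1-one | C=CCC1=C[C@](OC)([C@H](C)Cc2ccc(O[Si](C(C)C)(C(C)C)C(C)C)c(OC)c2)C(OC)=CC1=O | intermediate
13 | (4R)-4-[(2R)-1-(4-hydroxy-3-methoxyphenyl)propan-2-yl]-4,5-dimethoxy-2-(prop-2-en-1-yl)cyclohexa-2,5-dien-1-one | C=CCC1=C[C@](OC)([C@H](C)Cc2ccc(O)c(OC)c2)C(OC)=CC1=O | target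

**Total step count:** 7
**Longest linear sequence:** 5 steps (steps 1, 2, 5, 6, 7 from 1; equally steps 3, 4, 5, 6, 7 from 5)

**Steps most likely to fail**

1. Step 5. The boronate may fail to form at the aryllithium carbon that carries an ortho methoxy group, or pentavalent bismuth may transfer a phenyl group to the phenoxide instead of triggering the alkyl shift. The fallback sets out from 4 and comes back to the route at 12; it makes the C8–C4 bond at the dienone oxidation level by carbonyl addition.
 - Oxidation of 4 with PhI(OCOCF3)2 in MeCN–H2O (water adds to the brominated para carbon and HBr is lost) gives the quinone 2-methoxy-5-(prop-2-en-1-yl)cyclohexa-2,5-diene-1,4-dione F1.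
 - Separately, commercial 4-bromo-2-methoxyphenol is silylated (TIPSCl, imidazole) to (4-bromo-2-methoxyphenoxy)tri(propan-2-yl)silane F2, which with Mg in THF gives the Grignard reagent bromo{3-methoxy-4-[tri(propan-2-yl)silyloxy]phenyl}magnesium F3.
 - CuI-catalysed opening of commercial (S)-2-methyloxirane at its CH2 group gives (2S)-1-{3-methoxy-4-[tri(propan-2-yl)silyloxy]phenyl}propan-2-ol F4. PPh3, I2 and imidazole (Appel reaction, inversion) turn it into {4-[(2R)-2-iodopropyl]-2-methoxyphenoxy}tri(propan-2-yl)silane F5.
 - Iodine–lithium exchange with t-BuLi at −100 °C in pentane–Et2O gives, with retention, the secondary alkyllithium [(2R)-1-{3-methoxy-4-[tri(propan-2-yl)silyloxy]phenyl}propan-2-yl]lithium F6, which is added at once to F1. Of the two carbonyl groups of F1 only the one next to the methoxy-bearing carbon is not deactivated as a vinylogous ester, so 1,2-addition there gives lithium (1R)-2-methoxy-1-[(2R)-1-{3-methoxy-4-[tri(propan-2-yl)silyloxy]phenyl}propan-2-yl]-4-oxo-5-(prop-2-en-1-yl)cyclohexa-2,5-dien-1-olate F7. MeOTf in the same flask methylates F7 to 12.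
 - C8 then comes from (S)-2-methyloxirane (one inversion, two retentive steps). C4 is again under substrate control, and the 4-epimer is removed by chromatography.

2. Step 6. Methanol may add to both faces of C4 with little preference, and in part at an ortho carbon. The fallback sets out from 11 and comes back to 11. The unwanted epimer (4S)-4,5-dimethoxy-4-[(2R)-1-{3-methoxy-4-[tri(propan-2-yl)silyloxy]phenyl}propan-2-yl]-2-(prop-2-en-1-yl)cyclohexa-2,5-dien-1-one F8, separated from 12 by chromatography, is not discarded. Zn dust in AcOH cleaves its C4–OCH3 bond reductively and rearomatises ring A to 11, which is oxidised again. The C4 centre is thus set by repeated passes with recycling instead of by one selective addition.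

3. Step 2. The allyl group may migrate in part to the ortho carbon between the two oxygen substituents. The fallback sets out from 1 and comes back to the route at 4; it replaces the sigmatropic shift by a cross-coupling at a carbon fixed by halogenation. N-Iodosuccinimide in MeCN iodinates 1 at the less hindered of the two doubly activated positions (ortho to OH, para to OCH3) to give 4-bromo-2-iodo-5-methoxyphenol F9. Stille coupling with allylSnBu3 and Pd(PPh3)4, in which zerovalent palladium inserts into the C–I bond and leaves the C–Br bond, gives 4.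

**Further compounds**
F1 | step 5 | 2-methoxy-5-(prop-2-en-1-yl)cyclohexa-2,5-diene-1,4-dione | C=CCC1=CC(=O)C(OC)=CC1=O
F2 | step 5 | (4-bromo-2-methoxyphenoxy)tri(propan-2-yl)silane | COc1cc(Br)ccc1O[Si](C(C)C)(C(C)C)C(C)C
F3 | step 5 | bromo{3-methoxy-4-[tri(propan-2-yl)silyloxy]phenyl}magnesium | COc1cc([Mg]Br)ccc1O[Si](C(C)C)(C(C)C)C(C)C
F4 | step 5 | (2S)-1-{3-methoxy-4-[tri(propan-2-yl)silyloxy]phenyl}propan-2-ol | C[C@H](O)Cc1ccc(O[Si](C(C)C)(C(C)C)C(C)C)c(OC)c1
F5 | step 5 | {4-[(2R)-2-iodopropyl]-2-methoxyphenoxy}tri(propan-2-yl)silane | C[C@@H](I)Cc1ccc(O[Si](C(C)C)(C(C)C)C(C)C)c(OC)c1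
F6 | step 5 | [(2R)-1-{3-methoxy-4-[tri(propan-2-yl)silyloxy]phenyl}propan-2-yl]lithium | C[C@@H]([Li])Cc1ccc(O[Si](C(C)C)(C(C)C)C(C)C)c(OC)c1
F7 | step 5 | lithium (1R)-2-methoxy-1-[(2R)-1-{3-methoxy-4-[tri(propan-2-yl)silyloxy]phenyl}propan-2-yl]-4-oxo-5-(prop-2-en-1-yl)cyclohexa-2,5-dien-1-olate | C=CCC1=C[C@](O[Li])([C@H](C)Cc2ccc(O[Si](C(C)C)(C(C)C)C(C)C)c(OC)c2)C(OC)=CC1=O
F8 | step 6 | (4S)-4,5-dimethoxy-4-[(2R)-1-{3-methoxy-4-[tri(propan-2-yl)silyloxy]phenyl}propan-2-yl]-2-(prop-2-en-1-yl)cyclohexa-2,5-dien-1-one | C=CCC1=C[C@@](OC)([C@H](C)Cc2ccc(O[Si](C(C)C)(C(C)C)C(C)C)c(OC)c2)C(OC)=CC1=O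
F9 | step 2 | 4-bromo-2-iodo-5-methoxyphenol | COc1cc(O)c(I)cc1Br
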